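## Retrosynthetic overview

1. The target comes from a C1,C8-diol by one double oxidation after desilylation. The C1–C24 chain is closed at C11–C12 by Suzuki–Miyaura coupling of an east C1–C11 (E)-vinyl iodide with a C12–C24 (E)-alkenylboronate.
2. The C12–C24 boronate comes from a base-free Stille coupling at C17–C18 of a middle C12–C17 piece, carrying a (Z)-iodoalkene and a pinacol boronate, with a west lactone (E)-vinylstannane (C18–C24).
3. East fragment: Marshall–Tamaru propargylation (C8–C9, sets C9) of a tetrahydrofuran aldehyde. The tetrahydrofuran ring is formed first, by a new catalyst-controlled 5-exo oxa-Michael cyclisation of a δ-hydroxy β-methyl enal (C3–O bond, quaternary C3). That enal comes from Brown anti-crotylation and Negishi carboalumination.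
4. West fragment: the dihydropyranone ring is formed second, in its own branch, by ring-closing metathesis of the acrylate of a second Brown anti-crotylation product. One batch of the (E)-crotylborane serves both crotylations.
5. One Evans propargylation product, (R)-2-methylpent-4-ynal, supplies both C2–C6 (C5 centre) and C12–C16 (C15 centre).

Assumption: the SMILES is taken as the full definition of the target, i.e. 3R,5R,6R,7R,9R,15R,20R,21S and 10E,12E,16Z,18E with the chain numbered from the aldehyde carbon C1 to the lactone carbonyl C24 (ring oxygen between C3 and C6; trans-disubstituted lactone). This numbering is used in the "Why" lines.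

## Route

Step 1
Reactants: 1 (4S)-4-benzyl-3-propanoyl-1,3-oxazolidin-2-one; 2 3-bromoprop-1-yne
Product: 4 (4S)-4-benzyl-3-[(2R)-2-methylpent-4-ynoyl]-1,3-oxazolidin-2-one, via sodium enolate 3 (not isolated)
Conditions: NaN(SiMe3)2, THF, −78 °C; then 2, −78 → −40 °C
Reagents that add atoms: none
Why: Evans asymmetric alkylation, in which the chelated sodium (Z)-enolate is propargylated on the face away from the benzyl group and so sets the 2R methyl centre (later C5 and C15).

Step 2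
Reactants: 4 (4S)-4-benzyl-3-[(2R)-2-methylpent-4-ynoyl]-1,3-oxazolidin-2-one
Product: 5 (2R)-2-methylpent-4-yn-1-ol
Conditions: LiBH4, MeOH (1 equiv), Et2O, 0 °C
Reagents that add atoms: none
Why: Reductive cleavage of the N-acyl oxazolidinone gives the primary alcohol without touching the stereocentre or the alkyne and returns the auxiliary.

Step 3
Reactants: 5 (2R)-2-methylpent-4-yn-1-ol
Product: 6 (2R)-2-methylpent-4-ynal
Conditions: Dess–Martin periodinane, CH2Cl2, 0 °C → rt; filtered solution used at once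
Reagents that add atoms: none
Why: Dess–Martin oxidation is fast and near neutral, so the α-stereocentre of this volatile aldehyde is kept.

Step 4
Reactants: 7 (E)-but-2-ene
Product: 9 (E)-but-2-enyl-diisopinocampheylborane of the (+)-α-pinene series, via crotylpotassium 8 (not isolated)
Conditions: KOt-Bu, n-BuLi, THF, −78 → −45 °C; (−)-Ipc2BOMe [from (+)-α-pinene], −78 °C; BF3·OEt2, −78 °C; solution kept at −78 °C, divided in two and used at once in steps 5 and 19
Reagents that add atoms: (−)-B-methoxydiisopinocampheylborane, COB([C@@H]1C[C@@H]2C[C@H]([C@H]1C)C2(C)C)[C@@H]1C[C@@H]2C[C@H]([C@H]1C)C2(C)C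
Why: Schlosser-base allylic metalation of (E)-but-2-ene keeps the E geometry in the crotylpotassium, and borylation followed by abstraction of methoxide with BF3 gives the Brown (E)-crotylborane, which does not scramble by 1,3-boron shift at −78 °C; no stereocentre is formed.

Step 5
Reactants: 6 (2R)-2-methylpent-4-ynal; 9 (E)-but-2-enyl-diisopinocampheylborane of the (+)-α-pinene series
Product: 11 (3S,4R,5R)-3,5-dimethyloct-1-en-7-yn-4-ol, via borinate 10 (not isolated)
Conditions: 9 (cold THF solution from step 4), 6, −78 °C, 3 h; NaOH, H2O2, rt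
Reagents that add atoms: none
Why: Brown crotylboration through a chair Zimmerman–Traxler transition state, where the (E)-crotyl geometry gives the 6,7-anti relation and the isopinocampheyl groups override the weak Felkin bias of 6 to give 6R (5,6-anti), setting C6 and C7.

Step 6
Reactants: 11 (3S,4R,5R)-3,5-dimethyloct-1-en-7-yn-4-ol
Product: 13 (2E,5R,6R,7S)-3,5,7-trimethylnona-2,8-diene-1,6-diol, via vinylalane 12 (not isolated)
Conditions: Me3Al (4 equiv), Cp2ZrCl2 (0.3 equiv), CH2Cl2, 0 °C → rt; then n-BuLi, (CH2O)n, THF, −30 °C → rt; aq. HCl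
Reagents that add atoms: trimethylaluminium, C[Al](C)C; formaldehyde (as paraformaldehyde), C=O
Why: Negishi zirconium-catalysed carboalumination adds methyl and aluminium syn and regioselectively across the terminal alkyne (the alkene and the aluminium alkoxide are spectators), and trapping of the alkenylalane with formaldehyde with retention gives the (E)-trisubstituted allylic alcohol.

Step 7
Reactants: 13 (2E,5R,6R,7S)-3,5,7-trimethylnona-2,8-diene-1,6-diol
Product: 14 (2E,5R,6R,7S)-6-hydroxy-3,5,7-trimethylnona-2,8-dienal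
Conditions: MnO2 (20 equiv), CH2Cl2, rt
Reagents that add atoms: none
Why: Allylic oxidation with MnO2 touches only the primary allylic alcohol and leaves the C6 hydroxyl and the alkene geometry intact.

Step 8
Reactants: 14 (2E,5R,6R,7S)-6-hydroxy-3,5,7-trimethylnona-2,8-dienal
Product: 15 2-[(2R,4R,5R)-5-[(2S)-but-3-en-2-yl]-2,4-dimethyloxolan-2-yl]acetaldehyde
Conditions: N-[3,5-bis(trifluoromethyl)phenyl]squaramide derived from 9-amino-9-deoxy-epi-quinine or -epi-quinidine (10 mol%, whichever pseudoenantiomer leads to 15), 4 Å MS, toluene, −20 → 0 °C; cold filtration through silica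
Reagents that add atoms: none
Why: Proposed new method: the squaramide N–H pair is expected to bind the enal carbonyl while the quinuclidine nitrogen acts as general base for the C6 hydroxyl, so that the 5-exo-trig oxa-Michael addition takes place in one ordered assembly on the Re face of C3 (giving 3R; the choice of pseudoenantiomer would decide the face) under kinetic control at low temperature, before retro-addition can equilibrate the new tetrasubstituted ether centre; the closest known reaction type is the aminothiourea- or squaramide-catalysed cycloetherification of hydroxy enones, which has not been shown for β,β-disubstituted enals or for catalyst-controlled formation of a tetrasubstituted C–O centre in a chiral chain.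

Step 9
Reactants: 15 2-[(2R,4R,5R)-5-[(2S)-but-3-en-2-yl]-2,4-dimethyloxolan-2-yl]acetaldehyde
Product: 16 2-[(2R,4R,5R)-5-[(2S)-but-3-en-2-yl]-2,4-dimethyloxolan-2-yl]ethan-1-ol
Conditions: NaBH4, MeOH, 0 °C
Reagents that add atoms: none
Why: Borohydride reduction removes the β-alkoxy aldehyde before it can undergo retro-oxa-Michael reaction and puts C1 at the alcohol level for the end game.

Step 10
Reactants: 16 2-[(2R,4R,5R)-5-[(2S)-but-3-en-2-yl]-2,4-dimethyloxolan-2-yl]ethan-1-ol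
Product: 17 tert-butyl{2-[(2R,4R,5R)-5-[(2S)-but-3-en-2-yl]-2,4-dimethyloxolan-2-yl]ethoxy}dimethylsilane
Conditions: TBSCl, imidazole, CH2Cl2, rt
Reagents that add atoms: tert-butyldimethylsilyl chloride, CC(C)(C)[Si](C)(C)Cl
Why: Standard silylation of the primary alcohol.

Step 11
Reactants: 17 tert-butyl{2-[(2R,4R,5R)-5-[(2S)-but-3-en-2-yl]-2,4-dimethyloxolan-2-yl]ethoxy}dimethylsilane
Product: 19 (2R)-2-[(2R,3R,5R)-5-[2-(tert-butyldimethylsilyloxy)ethyl]-3,5-dimethyloxolan-2-yl]propanal, via ozonide 18 (not isolated)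
Conditions: O3, CH2Cl2, −78 °C; PPh3, −78 °C → rt
Reagents that add atoms: ozone, [O-][O+]=O
Why: Ozonolysis with reductive work-up cleaves the only alkene to the C8 aldehyde under neutral conditions that do not epimerise C7.

Step 12
Reactants: 20 (2S)-but-3-yn-2-ol
Product: 21 (2S)-but-3-yn-2-yl methanesulfonate
Conditions: MsCl, Et3N, CH2Cl2, −78 → 0 °C
Reagents that add atoms: methanesulfonyl chloride, CS(=O)(=O)Cl
Why: O-Sulfonylation with retention gives the propargylic electrophile.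

Step 13
Reactants: 19 (2R)-2-[(2R,3R,5R)-5-[2-(tert-butyldimethylsilyloxy)ethyl]-3,5-dimethyloxolan-2-yl]propanal; 21 (2S)-but-3-yn-2-yl methanesulfonate
Product: 23 (2S,3R,4R)-2-[(2R,3R,5R)-5-[2-(tert-butyldimethylsilyloxy)ethyl]-3,5-dimethyloxolan-2-yl]-4-methylhex-5-yn-3-ol, via allenylzinc 22 (not isolated)
Conditions: Pd(OAc)2 (5 mol%), PPh3 (5 mol%), Et2Zn (3 equiv), THF, −78 → −20 °C
Reagents that add atoms: none
Why: Marshall–Tamaru propargylation, in which zerovalent palladium displaces the mesylate anti (SN2'), the derived allenylzinc adds through a cyclic SE2' transition state with net inversion at the mesylate carbon (9R) and anti to the new C8 hydroxyl (8R, Felkin-matched with C7), the C8 centre being erased by the final oxidation.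

Step 14
Reactants: 23 (2S,3R,4R)-2-[(2R,3R,5R)-5-[2-(tert-butyldimethylsilyloxy)ethyl]-3,5-dimethyloxolan-2-yl]-4-methylhex-5-yn-3-ol
Product: 24 O-triethylsilyl ether of alcohol 23
Conditions: Et3SiOTf, 2,6-lutidine, CH2Cl2, −78 °C
Reagents that add atoms: triethylsilyl trifluoromethanesulfonate, CC[Si](CC)(CC)OS(=O)(=O)C(F)(F)F
Why: Silyl triflate silylation protects the hindered C8 hydroxyl as an ether that the final fluoride step removes easily.

Step 15
Reactants: 24 O-triethylsilyl ether of alcohol 23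
Product: 26 triethyl{[(2R,3R,4R)-2-[(2R,3R,5R)-5-[2-(tert-butyldimethylsilyloxy)ethyl]-3,5-dimethyloxolan-2-yl]-4-methylhept-5-yn-3-yl]oxy}silane, via lithium acetylide 25 (not isolated)
Conditions: n-BuLi, THF, −78 °C; MeI, −78 °C → rt
Reagents that add atoms: iodomethane, CI
Why: Acetylide alkylation installs the C11 methyl group without touching any stereocentre.

Step 16
Reactants: 26 triethyl{[(2R,3R,4R)-2-[(2R,3R,5R)-5-[2-(tert-butyldimethylsilyloxy)ethyl]-3,5-dimethyloxolan-2-yl]-4-methylhept-5-yn-3-yl]oxy}silane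
Product: 28 triethyl{[(2R,3R,4R,5E)-6-iodo-2-[(2R,3R,5R)-5-[2-(tert-butyldimethylsilyloxy)ethyl]-3,5-dimethyloxolan-2-yl]-4-methylhept-5-en-3-yl]oxy}silane, via alkenylzirconocene 27 (not isolated)
Conditions: Cp2Zr(H)Cl (3 equiv), THF, 50 °C; I2, 0 °C
Reagents that add atoms: iodine, II
Why: Hydrozirconation–iodination adds H and Zr syn with zirconium settling on the less hindered methyl-bearing carbon, and iodinolysis with retention gives the (E)-iodoalkene (C10=C11).

Step 17
Reactants: 6 (2R)-2-methylpent-4-ynal; 29 triphenyl(propyl)phosphonium bromide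
Product: 33 (4R,5Z)-6-iodo-4-methyloct-5-en-1-yne, via ylide 30 (not isolated), via iodophosphonium salt 31 (not isolated), via iodo ylide 32 (not isolated)
Conditions: 29, n-BuLi, THF, 0 °C → rt; I2, −78 °C; NaN(SiMe3)2, −20 °C; 6, −78 °C → rt
Reagents that add atoms: iodine, II
Why: Stork–Zhao–Wittig olefination with the α-iodo ylide gives the (Z)-iodoalkene under kinetic control (iodine cis to the chain, setting the later 16Z geometry) at a temperature that keeps C15 intact.

Step 18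
Reactants: 33 (4R,5Z)-6-iodo-4-methyloct-5-en-1-yne
Product: 34 2-[(1E,4R,5Z)-6-iodo-4-methylocta-1,5-dien-1-yl]-4,4,5,5-tetramethyl-1,3,2-dioxaborolane
Conditions: pinacolborane, Cp2Zr(H)Cl (10 mol%), Et3N (10 mol%), CH2Cl2, 40 °C
Reagents that add atoms: pinacolborane, [H]B1OC(C)(C)C(C)(C)O1
Why: Zirconium-catalysed syn hydroboration of the terminal alkyne gives the (E)-alkenylboronate while the iodoalkene is inert to the borane.

Step 19
Reactants: 35 3-(trimethylsilyl)prop-2-ynal; 9 (E)-but-2-enyl-diisopinocampheylborane of the (+)-α-pinene series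
Product: 37 (3S,4S)-4-methyl-1-(trimethylsilyl)hex-5-en-1-yn-3-ol, via borinate 36 (not isolated)
Conditions: 9 (second half of the cold THF solution from step 4), 35, −78 °C, 3 h; NaOH, H2O2, rt
Reagents that add atoms: none
Why: Brown crotylboration of an achiral ynal with the same batch of reagent 9 as in step 5, in which the same facial sense sets C20 and the (E)-crotyl geometry sets the anti C21 methyl (the later trans lactone).

Step 20
Reactants: 37 (3S,4S)-4-methyl-1-(trimethylsilyl)hex-5-en-1-yn-3-ol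
Product: 38 (3S,4S)-4-methylhex-5-en-1-yn-3-ol
Conditions: K2CO3 (0.2 equiv), MeOH, 0 °C
Reagents that add atoms: none
Why: Base-catalysed methanolysis of the alkynyl C–Si bond frees the terminal alkyne.

Step 21
Reactants: 38 (3S,4S)-4-methylhex-5-en-1-yn-3-ol
Product: 39 (1E,3S,4S)-4-methyl-1-(tributylstannyl)hexa-1,5-dien-3-ol
Conditions: Bu3SnH, PdCl2(PPh3)2 (2 mol%), THF, 0 °C
Reagents that add atoms: tributyltin hydride, CCCC[SnH](CCCC)CCCC
Why: Palladium-catalysed syn hydrostannation of the terminal alkyne places tin at the distal carbon to give the (E)-vinylstannane and leaves the alkene alone.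

Step 22
Reactants: 39 (1E,3S,4S)-4-methyl-1-(tributylstannyl)hexa-1,5-dien-3-ol
Product: 40 (1E,3S,4S)-4-methyl-1-(tributylstannyl)hexa-1,5-dien-3-yl prop-2-enoate
Conditions: acryloyl chloride, i-Pr2NEt, CH2Cl2, −78 → 0 °C
Reagents that add atoms: acryloyl chloride, C=CC(=O)Cl
Why: O-Acylation under basic conditions, which the acid-sensitive vinylstannane tolerates.

Step 23
Reactants: 40 (1E,3S,4S)-4-methyl-1-(tributylstannyl)hexa-1,5-dien-3-yl prop-2-enoate
Product: 41 (5S,6S)-5-methyl-6-[(E)-2-(tributylstannyl)ethenyl]-5,6-dihydro-2H-pyran-2-one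
Conditions: second-generation Grubbs catalyst RuCl2(=CHPh)(H2IMes)(PCy3) (5 mol%), CH2Cl2 (5 mM), 40 °C
Reagents that add atoms: none
Why: Ring-closing metathesis joins the terminal vinyl group and the acrylate into the six-membered unsaturated lactone, the bulky disubstituted vinylstannane being a bystander and no stereocentre being involved.

Step 24
Reactants: 34 2-[(1E,4R,5Z)-6-iodo-4-methylocta-1,5-dien-1-yl]-4,4,5,5-tetramethyl-1,3,2-dioxaborolane; 41 (5S,6S)-5-methyl-6-[(E)-2-(tributylstannyl)ethenyl]-5,6-dihydro-2H-pyran-2-one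
Product: 42 (5S,6R)-6-[(1E,3Z,5R,7E)-3-ethyl-5-methyl-8-(4,4,5,5-tetramethyl-1,3,2-dioxaborolan-2-yl)octa-1,3,7-trien-1-yl]-5-methyl-5,6-dihydro-2H-pyran-2-one
Conditions: Pd2(dba)3 (5 mol%), AsPh3 (20 mol%), CuI (10 mol%), DMF, rt
Reagents that add atoms: none
Why: Stille coupling proceeds with retention at both alkenes under base-free conditions, so the lactone survives and the pinacol boronate, which needs base to transmetalate, stays untouched.

Step 25
Reactants: 28 triethyl{[(2R,3R,4R,5E)-6-iodo-2-[(2R,3R,5R)-5-[2-(tert-butyldimethylsilyloxy)ethyl]-3,5-dimethyloxolan-2-yl]-4-methylhept-5-en-3-yl]oxy}silane; 42 (5S,6R)-6-[(1E,3Z,5R,7E)-3-ethyl-5-methyl-8-(4,4,5,5-tetramethyl-1,3,2-dioxaborolan-2-yl)octa-1,3,7-trien-1-yl]-5-methyl-5,6-dihydro-2H-pyran-2-one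
Product: 43 fully assembled C1–C24 lactone carrying C1-O-TBS and (8R)-C8-O-TES (all other stereocentres and alkene geometries as in the target)
Conditions: Pd(PPh3)4 (10 mol%), TlOEt (1.5 equiv), THF/H2O 3:1, rt
Reagents that add atoms: none
Why: Suzuki–Miyaura coupling, accelerated by TlOEt so that it is complete within minutes at room temperature, joins C11 and C12 with retention to give the (10E,12E)-diene.

Step 26
Reactants: 43 fully assembled C1–C24 lactone carrying C1-O-TBS and (8R)-C8-O-TES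
Product: 44 C1,C8-diol (target with CH2OH at C1 and (8R)-CHOH at C8)
Conditions: HF·pyridine, pyridine, THF, 0 °C → rt
Reagents that add atoms: none
Why: Buffered fluoride desilylation removes both silyl ethers without harming the lactone or the polyene.

Step 27
Reactants: 44 C1,C8-diol
Product: 45 target, 2-[(2R,4R,5R)-5-[(2R,4R,5E,7E,10R,11Z,13E)-12-ethyl-4,6,10-trimethyl-14-[(2R,3S)-3-methyl-6-oxo-2,3-dihydropyran-2-yl]-3-oxotetradeca-5,7,11,13-tetraen-2-yl]-2,4-dimethyloxolan-2-yl]acetaldehyde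
Conditions: Dess–Martin periodinane (3 equiv), NaHCO3, CH2Cl2, 0 °C → rt
Reagents that add atoms: none
Why: Buffered Dess–Martin oxidation converts the primary alcohol into the aldehyde and the secondary alcohol into the ketone in one operation without epimerising C7 or C9 or moving the β,γ-alkene.

## Compound list

1 | (4S)-4-benzyl-3-propanoyl-1,3-oxazolidin-2-one | CCC(=O)N1[C@@H](Cc2ccccc2)COC1=O | starting material
2 | 3-bromoprop-1-yne | BrCC#C | starting material
3 | sodium (Z)-enolate of 1 | C/C=C(\[O-])N1[C@@H](Cc2ccccc2)COC1=O.[Na+] | intermediate (not isolated)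
4 | (4S)-4-benzyl-3-[(2R)-2-methylpent-4-ynoyl]-1,3-oxazolidin-2-one | O=C([C@H](C)CC#C)N1[C@@H](Cc2ccccc2)COC1=O | intermediate
5 | (2R)-2-methylpent-4-yn-1-ol | OC[C@H](C)CC#C | intermediate
6 | (2R)-2-methylpent-4-ynal | O=C[C@H](C)CC#C | intermediate
7 | (E)-but-2-ene | C/C=C/C | starting material
8 | (E)-but-2-enylpotassium | C/C=C/C[K] | intermediate (not isolated)
9 | (E)-but-2-enyl-diisopinocampheylborane of the (+)-α-pinene series | C/C=C/CB([C@@H]1C[C@@H]2C[C@H]([C@H]1C)C2(C)C)[C@@H]1C[C@@H]2C[C@H]([C@H]1C)C2(C)C | intermediate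
10 | diisopinocampheylborinate of the crotylation adduct of 6 | C=C[C@H](C)[C@H](OB([C@@H]1C[C@@H]2C[C@H]([C@H]1C)C2(C)C)[C@@H]1C[C@@H]2C[C@H]([C@H]1C)C2(C)C)[C@H](C)CC#C | intermediate (not isolated)
11 | (3S,4R,5R)-3,5-dimethyloct-1-en-7-yn-4-ol | C=C[C@H](C)[C@H](O)[C@H](C)CC#C | intermediate
12 | O-aluminated (E)-alkenyldimethylalane from 11 | C=C[C@H](C)[C@H](O[Al](C)C)[C@H](C)C/C(C)=C/[Al](C)C | intermediate (not isolated)
13 | (2E,5R,6R,7S)-3,5,7-trimethylnona-2,8-diene-1,6-diol | C=C[C@H](C)[C@H](O)[C@H](C)C/C(C)=C/CO | intermediate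
14 | (2E,5R,6R,7S)-6-hydroxy-3,5,7-trimethylnona-2,8-dienal | C=C[C@H](C)[C@H](O)[C@H](C)C/C(C)=C/C=O | intermediate
15 | 2-[(2R,4R,5R)-5-[(2S)-but-3-en-2-yl]-2,4-dimethyloxolan-2-yl]acetaldehyde | C=C[C@H](C)[C@@H]1O[C@@](C)(CC=O)C[C@H]1C | intermediate
16 | 2-[(2R,4R,5R)-5-[(2S)-but-3-en-2-yl]-2,4-dimethyloxolan-2-yl]ethan-1-ol | C=C[C@H](C)[C@@H]1O[C@@](C)(CCO)C[C@H]1C | intermediate
17 | tert-butyl{2-[(2R,4R,5R)-5-[(2S)-but-3-en-2-yl]-2,4-dimethyloxolan-2-yl]ethoxy}dimethylsilane | C=C[C@H](C)[C@@H]1O[C@@](C)(CCO[Si](C)(C)C(C)(C)C)C[C@H]1C | intermediate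
18 | ozonide (1,2,4-trioxolane) of 17, mixture at the trioxolane carbon | O2OC(OC2)[C@H](C)[C@@H]1O[C@@](C)(CCO[Si](C)(C)C(C)(C)C)C[C@H]1C | intermediate (not isolated)
19 | (2R)-2-[(2R,3R,5R)-5-[2-(tert-butyldimethylsilyloxy)ethyl]-3,5-dimethyloxolan-2-yl]propanal | O=C[C@H](C)[C@@H]1O[C@@](C)(CCO[Si](C)(C)C(C)(C)C)C[C@H]1C | intermediate
20 | (2S)-but-3-yn-2-ol | C[C@H](O)C#C | starting material
21 | (2S)-but-3-yn-2-yl methanesulfonate | C[C@H](OS(C)(=O)=O)C#C | intermediate
22 | [(aR)-buta-1,2-dien-1-yl](ethyl)zinc | CC([H])=[C@]=C([H])[Zn]CC | intermediate (not isolated)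
23 | (2S,3R,4R)-2-[(2R,3R,5R)-5-[2-(tert-butyldimethylsilyloxy)ethyl]-3,5-dimethyloxolan-2-yl]-4-methylhex-5-yn-3-ol | C#C[C@@H](C)[C@@H](O)[C@H](C)[C@@H]1O[C@@](C)(CCO[Si](C)(C)C(C)(C)C)C[C@H]1C | intermediate
24 | O-triethylsilyl ether of alcohol 23 | C#C[C@@H](C)[C@@H](O[Si](CC)(CC)CC)[C@H](C)[C@@H]1O[C@@](C)(CCO[Si](C)(C)C(C)(C)C)C[C@H]1C | intermediate
25 | lithium acetylide of 24 | [Li]C#C[C@@H](C)[C@@H](O[Si](CC)(CC)CC)[C@H](C)[C@@H]1O[C@@](C)(CCO[Si](C)(C)C(C)(C)C)C[C@H]1C | intermediate (not isolated)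
26 | triethyl{[(2R,3R,4R)-2-[(2R,3R,5R)-5-[2-(tert-butyldimethylsilyloxy)ethyl]-3,5-dimethyloxolan-2-yl]-4-methylhept-5-yn-3-yl]oxy}silane | CC#C[C@@H](C)[C@@H](O[Si](CC)(CC)CC)[C@H](C)[C@@H]1O[C@@](C)(CCO[Si](C)(C)C(C)(C)C)C[C@H]1C | intermediate
27 | (E)-alkenylzirconocene chloride from 26 | Cl[Zr](C1C=CC=C1)(C1C=CC=C1)/C(C)=C/[C@@H](C)[C@@H](O[Si](CC)(CC)CC)[C@H](C)[C@@H]1O[C@@](C)(CCO[Si](C)(C)C(C)(C)C)C[C@H]1C | intermediate (not isolated)
28 | triethyl{[(2R,3R,4R,5E)-6-iodo-2-[(2R,3R,5R)-5-[2-(tert-butyldimethylsilyloxy)ethyl]-3,5-dimethyloxolan-2-yl]-4-methylhept-5-en-3-yl]oxy}silane | I/C(C)=C/[C@@H](C)[C@@H](O[Si](CC)(CC)CC)[C@H](C)[C@@H]1O[C@@](C)(CCO[Si](C)(C)C(C)(C)C)C[C@H]1C | intermediate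
29 | triphenyl(propyl)phosphonium bromide | CCC[P+](c1ccccc1)(c1ccccc1)c1ccccc1.[Br-] | starting material
30 | triphenyl(propylidene)phosphorane | CCC=P(c1ccccc1)(c1ccccc1)c1ccccc1 | intermediate (not isolated)
31 | (1-iodopropyl)triphenylphosphonium iodide | CCC(I)[P+](c1ccccc1)(c1ccccc1)c1ccccc1.[I-] | intermediate (not isolated)
32 | (1-iodopropylidene)triphenylphosphorane | CCC(I)=P(c1ccccc1)(c1ccccc1)c1ccccc1 | intermediate (not isolated)
33 | (4R,5Z)-6-iodo-4-methyloct-5-en-1-yne | CCC(=C/[C@H](C)CC#C)/I | intermediate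
34 | 2-[(1E,4R,5Z)-6-iodo-4-methylocta-1,5-dien-1-yl]-4,4,5,5-tetramethyl-1,3,2-dioxaborolane | CCC(=C/[C@H](C)C/C=C/B1OC(C)(C)C(C)(C)O1)/I | intermediate
35 | 3-(trimethylsilyl)prop-2-ynal | C[Si](C)(C)C#CC=O | starting material
36 | diisopinocampheylborinate of the crotylation adduct of 35 | C[Si](C)(C)C#C[C@@H](OB([C@@H]1C[C@@H]2C[C@H]([C@H]1C)C2(C)C)[C@@H]1C[C@@H]2C[C@H]([C@H]1C)C2(C)C)[C@@H](C)C=C | intermediate (not isolated)
37 | (3S,4S)-4-methyl-1-(trimethylsilyl)hex-5-en-1-yn-3-ol | C[Si](C)(C)C#C[C@@H](O)[C@@H](C)C=C | intermediate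
38 | (3S,4S)-4-methylhex-5-en-1-yn-3-ol | C#C[C@@H](O)[C@@H](C)C=C | intermediate
39 | (1E,3S,4S)-4-methyl-1-(tributylstannyl)hexa-1,5-dien-3-ol | CCCC[Sn](CCCC)(CCCC)/C=C/[C@@H](O)[C@@H](C)C=C | intermediate
40 | (1E,3S,4S)-4-methyl-1-(tributylstannyl)hexa-1,5-dien-3-yl prop-2-enoate | CCCC[Sn](CCCC)(CCCC)/C=C/[C@@H](OC(=O)C=C)[C@@H](C)C=C | intermediate
41 | (5S,6S)-5-methyl-6-[(E)-2-(tributylstannyl)ethenyl]-5,6-dihydro-2H-pyran-2-one | CCCC[Sn](CCCC)(CCCC)/C=C/[C@H]1OC(=O)C=C[C@@H]1C | intermediate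
42 | (5S,6R)-6-[(1E,3Z,5R,7E)-3-ethyl-5-methyl-8-(4,4,5,5-tetramethyl-1,3,2-dioxaborolan-2-yl)octa-1,3,7-trien-1-yl]-5-methyl-5,6-dihydro-2H-pyran-2-one | CCC(=C/[C@H](C)C/C=C/B1OC(C)(C)C(C)(C)O1)/C=C/[C@H]1OC(=O)C=C[C@@H]1C | intermediate
43 | fully assembled C1–C24 lactone with C1-O-TBS and (8R)-C8-O-TES | CCC(=C/[C@H](C)C/C=C/C(C)=C/[C@@H](C)[C@@H](O[Si](CC)(CC)CC)[C@H](C)[C@@H]1O[C@@](C)(CCO[Si](C)(C)C(C)(C)C)C[C@H]1C)/C=C/[C@H]1OC(=O)C=C[C@@H]1C | intermediate
44 | C1,C8-diol (C1 CH2OH; 8R CHOH) | CCC(=C/[C@H](C)C/C=C/C(C)=C/[C@@H](C)[C@@H](O)[C@H](C)[C@@H]1O[C@@](C)(CCO)C[C@H]1C)/C=C/[C@H]1OC(=O)C=C[C@@H]1C | intermediate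
45 | 2-[(2R,4R,5R)-5-[(2R,4R,5E,7E,10R,11Z,13E)-12-ethyl-4,6,10-trimethyl-14-[(2R,3S)-3-methyl-6-oxo-2,3-dihydropyran-2-yl]-3-oxotetradeca-5,7,11,13-tetraen-2-yl]-2,4-dimethyloxolan-2-yl]acetaldehyde | CCC(=C/[C@H](C)C/C=C/C(C)=C/[C@@H](C)C(=O)[C@H](C)[C@@H]1O[C@@](C)(CC=O)C[C@H]1C)/C=C/[C@H]1OC(=O)C=C[C@@H]1C | target

## Step count and risks

Total: 27 steps. Longest linear sequence: 17 steps (steps 1–3, 5–11, 13–16, 25–27).

**Step 8 (the new oxa-Michael cyclisation).** It may be slow at the β,β-disubstituted enal, or retro-addition may erode the selectivity at C3. The fallback uses known chemistry, sets out from diol 13 and returns at aldehyde 15. Sharpless asymmetric epoxidation of 13 (Ti(Oi-Pr)4, L-(+)-diethyl tartrate, t-BuOOH, 4 Å MS, CH2Cl2, −20 °C) gives [(2S,3S)-3-[(2R,3R,4S)-3-hydroxy-2,4-dimethylhex-5-en-1-yl]-3-methyloxiran-2-yl]methanol F1. Camphorsulfonic acid then lets the C6 hydroxyl open the epoxide 5-exo at the tertiary carbon with inversion, giving (1S)-1-[(2R,4R,5R)-5-[(2S)-but-3-en-2-yl]-2,4-dimethyloxolan-2-yl]ethane-1,2-diol F2 with C3 already R. NaIO4 in THF/H2O cleaves the diol to (2R,4R,5R)-5-[(2S)-but-3-en-2-yl]-2,4-dimethyloxolane-2-carbaldehyde F3. Wittig methoxymethylenation (MeOCH2PPh3Cl, KOt-Bu, THF) gives (2R,3R,5R)-2-[(2S)-but-3-en-2-yl]-5-(2-methoxyethenyl)-3,5-dimethyloxolane F4, and hydrolysis with dilute HCl in THF at 0 °C gives 15.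

**Step 23 (ring-closing metathesis next to a vinylstannane).** The ruthenium carbene may engage or degrade the stannane. The fallback closes the ring before tin is introduced; it sets out from alcohol 37 and returns at stannane 41. Acryloylation of 37 gives (3S,4S)-4-methyl-1-(trimethylsilyl)hex-5-en-1-yn-3-yl prop-2-enoate F5. Ring-closing metathesis with the same catalyst, the silyl-capped alkyne being inert, gives (5S,6S)-5-methyl-6-[2-(trimethylsilyl)ethynyl]-5,6-dihydro-2H-pyran-2-one F6. Buffered desilylation (Bu4NF, AcOH, THF, 0 °C) gives (5S,6S)-6-ethynyl-5-methyl-5,6-dihydro-2H-pyran-2-one F7, and hydrostannation (Bu3SnH, PdCl2(PPh3)2, THF, 0 °C) gives 41.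

**Step 25 (Suzuki coupling beside the lactone).** The allylic, unsaturated lactone may not survive the ethoxide base or zerovalent palladium. The fallback masks the lactone as a lactol ether through both couplings; it sets out from stannane 41 and returns at the target 45. Reduction of 41 with i-Bu2AlH (CH2Cl2, −78 °C) gives (5S,6S)-5-methyl-6-[(E)-2-(tributylstannyl)ethenyl]-5,6-dihydro-2H-pyran-2-ol F8. Propan-2-ol with pyridinium p-toluenesulfonate gives the isopropyl acetal tributyl{(E)-2-[(2S,3S)-3-methyl-6-(propan-2-yloxy)-3,6-dihydro-2H-pyran-2-yl]ethenyl}stannane F9. Stille coupling of F9 with iodide 34 under the conditions of step 24 gives the C12–C24 boronate with the lactol isopropyl acetal F10. Suzuki coupling of F10 with iodide 28 under the conditions of step 25, with no lactone present, gives the fully assembled bis-silyl ether isopropyl acetal F11. HF·pyridine followed by pyridinium p-toluenesulfonate in acetone/H2O gives the C1,C8-diol lactol F12, and Dess–Martin periodinane with NaHCO3 oxidises all three hydroxyl groups at once to give 45.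

## Further compounds

F1 | step 8 | [(2S,3S)-3-[(2R,3R,4S)-3-hydroxy-2,4-dimethylhex-5-en-1-yl]-3-methyloxiran-2-yl]methanol | C=C[C@H](C)[C@H](O)[C@H](C)C[C@]1(C)O[C@H]1CO
F2 | step 8 | (1S)-1-[(2R,4R,5R)-5-[(2S)-but-3-en-2-yl]-2,4-dimethyloxolan-2-yl]ethane-1,2-diol | C=C[C@H](C)[C@@H]1O[C@@](C)([C@@H](O)CO)C[C@H]1C
F3 | step 8 | (2R,4R,5R)-5-[(2S)-but-3-en-2-yl]-2,4-dimethyloxolane-2-carbaldehyde | C=C[C@H](C)[C@@H]1O[C@@](C)(C=O)C[C@H]1C
F4 | step 8 | (2R,3R,5R)-2-[(2S)-but-3-en-2-yl]-5-(2-methoxyethenyl)-3,5-dimethyloxolane (E/Z mixture) | C=C[C@H](C)[C@@H]1O[C@@](C)(C=COC)C[C@H]1C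
F5 | step 23 | (3S,4S)-4-methyl-1-(trimethylsilyl)hex-5-en-1-yn-3-yl prop-2-enoate | C[Si](C)(C)C#C[C@@H](OC(=O)C=C)[C@@H](C)C=C
F6 | step 23 | (5S,6S)-5-methyl-6-[2-(trimethylsilyl)ethynyl]-5,6-dihydro-2H-pyran-2-one | C[Si](C)(C)C#C[C@H]1OC(=O)C=C[C@@H]1C
F7 | step 23 | (5S,6S)-6-ethynyl-5-methyl-5,6-dihydro-2H-pyran-2-one | C#C[C@H]1OC(=O)C=C[C@@H]1C
F8 | step 25 | (5S,6S)-5-methyl-6-[(E)-2-(tributylstannyl)ethenyl]-5,6-dihydro-2H-pyran-2-ol (anomer mixture) | CCCC[Sn](CCCC)(CCCC)/C=C/[C@H]1OC(O)C=C[C@@H]1C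
F9 | step 25 | tributyl{(E)-2-[(2S,3S)-3-methyl-6-(propan-2-yloxy)-3,6-dihydro-2H-pyran-2-yl]ethenyl}stannane (anomer mixture) | CCCC[Sn](CCCC)(CCCC)/C=C/[C@H]1OC(OC(C)C)C=C[C@@H]1C
F10 | step 25 | C12–C24 pinacol boronate with the lactol isopropyl acetal (anomer mixture) | CCC(=C/[C@H](C)C/C=C/B1OC(C)(C)C(C)(C)O1)/C=C/[C@H]1OC(OC(C)C)C=C[C@@H]1C
F11 | step 25 | fully assembled C1-O-TBS, C8-O-TES lactol isopropyl acetal (anomer mixture) | CCC(=C/[C@H](C)C/C=C/C(C)=C/[C@@H](C)[C@@H](O[Si](CC)(CC)CC)[C@H](C)[C@@H]1O[C@@](C)(CCO[Si](C)(C)C(C)(C)C)C[C@H]1C)/C=C/[C@H]1OC(OC(C)C)C=C[C@@H]1C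
F12 | step 25 | C1,C8-diol lactol (anomer mixture) | CCC(=C/[C@H](C)C/C=C/C(C)=C/[C@@H](C)[C@@H](O)[C@H](C)[C@@H]1O[C@@](C)(CCO)C[C@H]1C)/C=C/[C@H]1OC(O)C=C[C@@H]1C
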